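**Plan**

1. Ring feature: in the 1,2-dioxane (O1–O2–C3–C4–C5–C6, with CH2CO2H on C3 and the methoxy ketal at C6), C4–C5 is the only ring bond between two methylene carbons. It is cut as an alkene, leading back to an acyclic dialkyl peroxide with one vinyl group on C3 and one on C6; metathesis and then diimide rebuild it without touching O1–O2.
2. Further cuts: the C(sp)–C(sp2) bond of the enyne (Sonogashira), the terminal alkyne carbon (Seyferth–Gilbert), O2–C3 (SN2 of a peroxide anion on an α-triflyloxy lactone), O1–C6 (H2O2 addition to an allenyl ether) and the C6–side-chain bond (alkylation of lithiated methoxyallene).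
3. Forward order: the C6 hydroperoxy ketal is made and O-alkylated by the lactone triflate; the lactone carbonyl becomes the C3 vinyl group and its CH2CH2O arm becomes CH2CO2Me; metathesis closes the only ring, diimide saturates it, and the side chain is then grown outward from C6.
4. Stereochemistry: C3 comes from commercial (S)-α-hydroxy-γ-butyrolactone through one SN2 inversion. C6 is set late by acid-catalysed anomeric equilibration (OMe axial, cis to the C3 arm). The E alkene comes from a Takai olefination and is retained in the coupling.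

Key step: step 9

Remark: one-carbon homologation of an aldehyde to the alkyne requires four carbons between C6 and the silyloxy oxygen, so the ketal fragment is a 7-silyloxyhept-1-en-3-yl unit; compounds 5 and 8–20 are carried as mixtures of epimers at the ketal carbon, which is fixed only in step 14.

**Step 1**
Reactants: 1 methoxyallene; 2 tert-butyl(4-iodobutoxy)dimethylsilane
Product: 4 tert-butyl[(5-methoxyhepta-5,6-dien-1-yl)oxy]dimethylsilane, via 1-lithio-1-methoxyallene 3 (not isolated)
Conditions: n-BuLi (1.1 equiv), THF, −78 °C; then 2, −78 °C → rt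
Reagents that add atoms: none
Why: Deprotonation of the alkoxyallene at the oxygen-bearing carbon and SN2 alkylation of the allenyllithium by a primary iodide should give the 1,1-disubstituted allenyl ether, whose three allene carbons become C6 and its vinyl group.

**Step 2**
Reactants: 4 tert-butyl[(5-methoxyhepta-5,6-dien-1-yl)oxy]dimethylsilane
Product: 5 7-[(tert-butyldimethylsilyl)oxy]-3-methoxyhept-1-en-3-yl hydroperoxide (racemic)
Conditions: anhydrous H2O2 in Et2O (8 equiv), PPTS (5 mol %), 0 °C; NaHCO3 wash
Reagents that add atoms: hydrogen peroxide, OO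
Why: Acid-catalysed Markovnikov addition of H2O2 to an enol ether (α-alkoxy hydroperoxide synthesis): protonation of the central allene carbon gives a methoxy-stabilised allyl cation that should be captured at the oxygen-bearing carbon, as alcohols are in their addition to alkoxyallenes; the ketal centre forms as a racemate and is corrected in step 14.

**Step 3**
Reactants: 6 (S)-3-hydroxyoxolan-2-one [(S)-α-hydroxy-γ-butyrolactone]
Product: 7 (S)-2-oxooxolan-3-yl trifluoromethanesulfonate
Conditions: Tf2O (1.1 equiv), 2,6-lutidine (1.2 equiv), CH2Cl2, −78 → −40 °C; used without storage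
Reagents that add atoms: trifluoromethanesulfonic anhydride, O=S(=O)(OS(=O)(=O)C(F)(F)F)C(F)(F)F
Why: O-Sulfonylation (alcohol triflation) leaves the C–O bond and the (S) configuration untouched and places the best leaving group on a carbon whose SN2 reactivity is raised, and whose ionisation is suppressed, by the adjacent lactone carbonyl.

**Step 4**
Reactants: 5 7-[(tert-butyldimethylsilyl)oxy]-3-methoxyhept-1-en-3-yl hydroperoxide; 7 (S)-2-oxooxolan-3-yl trifluoromethanesulfonate
Product: 9 (3R)-3-({7-[(tert-butyldimethylsilyl)oxy]-3-methoxyhept-1-en-3-yl}peroxy)oxolan-2-one (ketal epimers), via potassium alkylperoxide 8 (not isolated)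
Conditions: 5 (1.2 equiv), KOtBu (1.15 equiv), THF, −78 °C; then 7, −78 → −30 °C
Reagents that add atoms: none
Why: Williamson-type O-alkylation of a peroxide anion by an alkyl triflate: back-side SN2 attack at the carbon α to the lactone carbonyl inverts (S)-C–OTf to (R)-C–OO, the future C3 of the dioxane, and at −78 °C substitution should outrun E2 loss of triflate to the butenolide.

**Step 5**
Reactants: 9 (3R)-3-({7-[(tert-butyldimethylsilyl)oxy]-3-methoxyhept-1-en-3-yl}peroxy)oxolan-2-one
Product: 10 (3R)-3-({7-[(tert-butyldimethylsilyl)oxy]-3-methoxyhept-1-en-3-yl}peroxy)oxolan-2-ol (mixture of epimers)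
Conditions: i-Bu2AlH (1.2 equiv), CH2Cl2, −78 °C; MeOH, then aq. potassium sodium tartrate
Reagents that add atoms: none
Why: Half-reduction of a lactone to the lactol stops at the tetrahedral aluminium alkoxide at −78 °C, a hydride reduction that dialkyl peroxides and peroxyketals are known to survive at this temperature; the peroxy-bearing stereocentre is not involved.

**Step 6**
Reactants: 10 (3R)-3-({7-[(tert-butyldimethylsilyl)oxy]-3-methoxyhept-1-en-3-yl}peroxy)oxolan-2-ol
Product: 12 (3R)-3-({7-[(tert-butyldimethylsilyl)oxy]-3-methoxyhept-1-en-3-yl}peroxy)pent-4-en-1-ol, via hydroxy aldehyde 11 (not isolated)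
Conditions: Ph3PCH3Br (3.5 equiv), KN(SiMe3)2 (3.3 equiv), THF, 0 °C; then 10, −78 → 0 °C
Reagents that add atoms: methyltriphenylphosphonium bromide, C[P+](c1ccccc1)(c1ccccc1)c1ccccc1.[Br-]
Why: Wittig methylenation of a lactol through its open hydroxy aldehyde tautomer; addition of the unstabilised ylide to the α-peroxy aldehyde at low temperature should be faster than its enolisation, so the (R) centre is kept and the C3 vinyl group is installed.

**Step 7**
Reactants: 12 (3R)-3-({7-[(tert-butyldimethylsilyl)oxy]-3-methoxyhept-1-en-3-yl}peroxy)pent-4-en-1-ol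
Product: 14 (3R)-3-({7-[(tert-butyldimethylsilyl)oxy]-3-methoxyhept-1-en-3-yl}peroxy)pent-4-enoic acid, via aldehyde 13 (not isolated)
Conditions: TEMPO (0.2 equiv), PhI(OAc)2 (2.5 equiv), MeCN/aq. phosphate buffer (pH 7) 1:1, 0 °C → rt; crude acid used at once
Reagents that add atoms: water, O
Why: TEMPO-catalysed oxidation with PhI(OAc)2 takes a primary alcohol through the aldehyde hydrate to the acid without touching alkenes or the O–O bond, and the pH 7 buffer should protect the acid-labile allylic peroxyketal.

**Step 8**
Reactants: 14 (3R)-3-({7-[(tert-butyldimethylsilyl)oxy]-3-methoxyhept-1-en-3-yl}peroxy)pent-4-enoic acid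
Product: 15 methyl (3R)-3-({7-[(tert-butyldimethylsilyl)oxy]-3-methoxyhept-1-en-3-yl}peroxy)pent-4-enoate (ketal epimers)
Conditions: Me3SiCHN2 (2 M in hexanes, 1.5 equiv), toluene/MeOH 4:1, 0 °C
Reagents that add atoms: (trimethylsilyl)diazomethane, C[Si](C)(C)C=[N+]=[N-]
Why: O-Methylation of a carboxylic acid by (trimethylsilyl)diazomethane in methanol is fast and essentially neutral, so the peroxyketal, the silyl ether and the allylic peroxide stereocentre should be unaffected.

**Step 9**
Reactants: 15 methyl (3R)-3-({7-[(tert-butyldimethylsilyl)oxy]-3-methoxyhept-1-en-3-yl}peroxy)pent-4-enoate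
Product: 16 methyl 2-[(3R)-6-{4-[(tert-butyldimethylsilyl)oxy]butyl}-6-methoxy-3,6-dihydro-1,2-dioxin-3-yl]acetate (C6 epimers)
Conditions: second-generation Grubbs catalyst (H2IMes)(PCy3)Cl2Ru=CHPh (5–10 mol %), degassed CH2Cl2 (0.005 M), 40 °C; ethyl vinyl ether quench
Reagents that add atoms: none
Why: The ruthenium benzylidene exchanges onto the less hindered C3 vinyl group by [2+2] cycloaddition and cycloreversion, the new alkylidene adds intramolecularly to the vinyl group on the quaternary ketal carbon C6 to give a ruthenacyclobutane, and cycloreversion releases the C4=C5 alkene and a ruthenium methylidene that is lost as ethene in the next turnover. The closest known reactions are ring-closing olefin metathesis of dienes with allylic oxygen substituents and of unsaturated dialkyl peroxides with ruthenium carbenes. The 3,6-dihydro-1,2-dioxine closes as a six-membered ring from an acyclic 1,7-diene whose tether contains the O1–O2 bond, both new sp2 carbons ending up inside the ring. No stereocentre is created: C3 is already fixed from the lactone and both C6 epimers should cyclise. The step needs chemoselectivity for metathesis over ruthenium-induced O–O cleavage and alkene isomerisation; a fully alkylated peroxide without O–H, flanked by a bulky ketal carbon, is a poor ligand and a poor oxidant for the carbene, and high dilution, gentle heating and escape of ethene keep the reaction short.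

**Step 10**
Reactants: 16 methyl 2-[(3R)-6-{4-[(tert-butyldimethylsilyl)oxy]butyl}-6-methoxy-3,6-dihydro-1,2-dioxin-3-yl]acetate
Product: 17 methyl 2-[(3S)-6-{4-[(tert-butyldimethylsilyl)oxy]butyl}-6-methoxy-1,2-dioxan-3-yl]acetate (C6 epimers)
Conditions: KO2CN=NCO2K (10 equiv), AcOH (20 equiv, slow addition), CH2Cl2, 0 °C → rt
Reagents that add atoms: none
Why: Diimide reduction: HN=NH transfers H2 to the cis-disubstituted ring alkene in a concerted, metal-free syn addition that leaves the O–O bond, ester and silyl ether intact (the descriptor at C3 changes from R to S only because the CIP priorities change).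

**Step 11**
Reactants: 17 methyl 2-[(3S)-6-{4-[(tert-butyldimethylsilyl)oxy]butyl}-6-methoxy-1,2-dioxan-3-yl]acetate
Product: 18 methyl 2-[(3S)-6-(4-hydroxybutyl)-6-methoxy-1,2-dioxan-3-yl]acetate (C6 epimers)
Conditions: Bu4NF (2 equiv), AcOH (2 equiv), THF, 0 °C → rt
Reagents that add atoms: none
Why: Fluoride-induced desilylation of a primary silyl ether; the acetic acid buffer keeps the medium near neutral, so that neither base-induced β-elimination of the peroxide from the ester nor acid-induced spiroketalisation of the new hydroxyl onto C6 should occur.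

**Step 12**
Reactants: 18 methyl 2-[(3S)-6-(4-hydroxybutyl)-6-methoxy-1,2-dioxan-3-yl]acetate
Product: 19 methyl 2-[(3S)-6-methoxy-6-(4-oxobutyl)-1,2-dioxan-3-yl]acetate (C6 epimers)
Conditions: Dess–Martin periodinane (1.3 equiv), NaHCO3 (5 equiv), CH2Cl2, 0 °C → rt
Reagents that add atoms: none
Why: Dess–Martin oxidation of a primary alcohol to the aldehyde is non-acidic under hydrogencarbonate buffering and is compatible with peroxides and ketals.

**Step 13**
Reactants: 19 methyl 2-[(3S)-6-methoxy-6-(4-oxobutyl)-1,2-dioxan-3-yl]acetate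
Product: 20 methyl 2-[(3S)-6-methoxy-6-(pent-4-yn-1-yl)-1,2-dioxan-3-yl]acetate (C6 epimers)
Conditions: dimethyl (1-diazo-2-oxopropyl)phosphonate (1.5 equiv), K2CO3 (2 equiv), MeOH, 0 °C → rt
Reagents that add atoms: dimethyl (1-diazo-2-oxopropyl)phosphonate, COP(=O)(OC)C(=[N+]=[N-])C(C)=O
Why: Seyferth–Gilbert homologation with the Ohira–Bestmann reagent converts the aldehyde into the terminal alkyne with one added carbon under weakly basic conditions in methanol, which a methyl ester and a ring-bound peroxyketal should tolerate.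

**Step 14**
Reactants: 20 methyl 2-[(3S)-6-methoxy-6-(pent-4-yn-1-yl)-1,2-dioxan-3-yl]acetate
Product: 21 methyl 2-[(3S,6R)-6-methoxy-6-(pent-4-yn-1-yl)-1,2-dioxan-3-yl]acetate
Conditions: CSA (0.1 equiv), MeOH, rt, to constant epimer ratio; Et3N; chromatography, minor epimer resubmitted
Reagents that add atoms: methanol, CO
Why: Acid-catalysed anomeric equilibration of the cyclic methoxy peroxyketal through its oxocarbenium ion in methanol should favour the chair with OMe axial (anomeric effect) and both carbon substituents equatorial, which for (3S) is the (6R) epimer with OMe cis to the acetate arm; no free hydroxyl is present that could divert the cation to a spiroketal.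

**Step 15**
Reactants: 22 undec-10-en-2-one
Product: 24 9-oxodecanal, via ozonide 23 (not isolated)
Conditions: O3, CH2Cl2, −78 °C; then PPh3 (1.2 equiv), −78 °C → rt
Reagents that add atoms: ozone, [O-][O+]=O
Why: Ozonolysis of the terminal alkene with reductive work-up should give the aldehyde one carbon shorter, the saturated methyl ketone being inert to ozone.

**Step 16**
Reactants: 24 9-oxodecanal
Product: 25 (10E)-11-iodoundec-10-en-2-one
Conditions: CrCl2 (6 equiv), CHI3 (2 equiv), THF/1,4-dioxane, 0 °C → rt
Reagents that add atoms: iodoform, IC(I)I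
Why: Takai olefination: the geminal dichromium species from CHI3 and CrCl2 adds to the aldehyde in preference to the ketone and anti elimination should give the (E)-alkenyl iodide.

**Step 17**
Reactants: 21 methyl 2-[(3S,6R)-6-methoxy-6-(pent-4-yn-1-yl)-1,2-dioxan-3-yl]acetate; 25 (10E)-11-iodoundec-10-en-2-one
Product: 26 methyl 2-[(3S,6R)-6-methoxy-6-[(6E)-15-oxohexadec-6-en-4-yn-1-yl]-1,2-dioxan-3-yl]acetate
Conditions: Pd(PPh3)4 (5 mol %), CuI (10 mol %), Et3N (3 equiv), degassed THF, rt
Reagents that add atoms: none
Why: Sonogashira coupling of a terminal alkyne with an (E)-alkenyl iodide under zerovalent palladium and CuI catalysis proceeds at room temperature with retention of alkene geometry, conditions that saturated 1,2-dioxanes, esters and ketones should tolerate.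

**Step 18**
Reactants: 26 methyl 2-[(3S,6R)-6-methoxy-6-[(6E)-15-oxohexadec-6-en-4-yn-1-yl]-1,2-dioxan-3-yl]acetate
Product: 27 2-[(3S,6R)-6-methoxy-6-[(6E)-15-oxohexadec-6-en-4-yn-1-yl]-1,2-dioxan-3-yl]acetic acid
Conditions: LiOH (3 equiv), THF/H2O 3:1, 0 °C → rt; then 0.5 M HCl to pH 4 at 0 °C
Reagents that add atoms: lithium hydroxide, [Li+].[OH-]
Why: Saponification of the methyl ester; the peroxyketal is stable to base, and retro-oxa-Michael opening of the ring-bound β-peroxy ester should be slow at 0 °C, so the two stereocentres are kept.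

**Compound list**

1 | methoxyallene (1-methoxypropa-1,2-diene) | COC=C=C | starting material
2 | tert-butyl(4-iodobutoxy)dimethylsilane | CC(C)(C)[Si](C)(C)OCCCCI | starting material
3 | 1-lithio-1-methoxyallene (not isolated) | [Li]C(OC)=C=C | intermediate
4 | tert-butyl[(5-methoxyhepta-5,6-dien-1-yl)oxy]dimethylsilane | C=C=C(OC)CCCCO[Si](C)(C)C(C)(C)C | intermediate
5 | 7-[(tert-butyldimethylsilyl)oxy]-3-methoxyhept-1-en-3-yl hydroperoxide (racemic) | COC(C=C)(CCCCO[Si](C)(C)C(C)(C)C)OO | intermediate
6 | (S)-3-hydroxyoxolan-2-one [(S)-α-hydroxy-γ-butyrolactone] | O[C@H]1CCOC1=O | starting material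
7 | (S)-2-oxooxolan-3-yl trifluoromethanesulfonate | O=S(=O)(O[C@H]1CCOC1=O)C(F)(F)F | intermediate
8 | potassium 7-[(tert-butyldimethylsilyl)oxy]-3-methoxyhept-1-en-3-yl peroxide (not isolated) | COC(C=C)(CCCCO[Si](C)(C)C(C)(C)C)O[O-].[K+] | intermediate
9 | (3R)-3-({7-[(tert-butyldimethylsilyl)oxy]-3-methoxyhept-1-en-3-yl}peroxy)oxolan-2-one (ketal epimers) | COC(C=C)(CCCCO[Si](C)(C)C(C)(C)C)OO[C@@H]1CCOC1=O | intermediate
10 | (3R)-3-({7-[(tert-butyldimethylsilyl)oxy]-3-methoxyhept-1-en-3-yl}peroxy)oxolan-2-ol (mixture of epimers) | COC(C=C)(CCCCO[Si](C)(C)C(C)(C)C)OO[C@@H]1CCOC1O | intermediate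
11 | (2R)-2-({7-[(tert-butyldimethylsilyl)oxy]-3-methoxyhept-1-en-3-yl}peroxy)-4-hydroxybutanal (open tautomer of 10, not isolated) | COC(C=C)(CCCCO[Si](C)(C)C(C)(C)C)OO[C@@H](C=O)CCO | intermediate
12 | (3R)-3-({7-[(tert-butyldimethylsilyl)oxy]-3-methoxyhept-1-en-3-yl}peroxy)pent-4-en-1-ol (ketal epimers) | COC(C=C)(CCCCO[Si](C)(C)C(C)(C)C)OO[C@@H](C=C)CCO | intermediate
13 | (3R)-3-({7-[(tert-butyldimethylsilyl)oxy]-3-methoxyhept-1-en-3-yl}peroxy)pent-4-enal (not isolated) | COC(C=C)(CCCCO[Si](C)(C)C(C)(C)C)OO[C@@H](C=C)CC=O | intermediate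
14 | (3R)-3-({7-[(tert-butyldimethylsilyl)oxy]-3-methoxyhept-1-en-3-yl}peroxy)pent-4-enoic acid (ketal epimers) | COC(C=C)(CCCCO[Si](C)(C)C(C)(C)C)OO[C@@H](C=C)CC(=O)O | intermediate
15 | methyl (3R)-3-({7-[(tert-butyldimethylsilyl)oxy]-3-methoxyhept-1-en-3-yl}peroxy)pent-4-enoate (ketal epimers) | COC(C=C)(CCCCO[Si](C)(C)C(C)(C)C)OO[C@@H](C=C)CC(=O)OC | intermediate
16 | methyl 2-[(3R)-6-{4-[(tert-butyldimethylsilyl)oxy]butyl}-6-methoxy-3,6-dihydro-1,2-dioxin-3-yl]acetate (C6 epimers) | COC1(CCCCO[Si](C)(C)C(C)(C)C)C=C[C@@H](CC(=O)OC)OO1 | intermediate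
17 | methyl 2-[(3S)-6-{4-[(tert-butyldimethylsilyl)oxy]butyl}-6-methoxy-1,2-dioxan-3-yl]acetate (C6 epimers) | COC1(CCCCO[Si](C)(C)C(C)(C)C)CC[C@@H](CC(=O)OC)OO1 | intermediate
18 | methyl 2-[(3S)-6-(4-hydroxybutyl)-6-methoxy-1,2-dioxan-3-yl]acetate (C6 epimers) | COC1(CCCCO)CC[C@@H](CC(=O)OC)OO1 | intermediate
19 | methyl 2-[(3S)-6-methoxy-6-(4-oxobutyl)-1,2-dioxan-3-yl]acetate (C6 epimers) | COC1(CCCC=O)CC[C@@H](CC(=O)OC)OO1 | intermediate
20 | methyl 2-[(3S)-6-methoxy-6-(pent-4-yn-1-yl)-1,2-dioxan-3-yl]acetate (C6 epimers) | COC1(CCCC#C)CC[C@@H](CC(=O)OC)OO1 | intermediate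
21 | methyl 2-[(3S,6R)-6-methoxy-6-(pent-4-yn-1-yl)-1,2-dioxan-3-yl]acetate | CO[C@@]1(CCCC#C)CC[C@@H](CC(=O)OC)OO1 | intermediate
22 | undec-10-en-2-one | CC(=O)CCCCCCCC=C | starting material
23 | 9-(1,2,4-trioxolan-3-yl)nonan-2-one (ozonide, not isolated) | CC(=O)CCCCCCCC1OOCO1 | intermediate
24 | 9-oxodecanal | CC(=O)CCCCCCCC=O | intermediate
25 | (10E)-11-iodoundec-10-en-2-one | CC(=O)CCCCCCC/C=C/I | intermediate
26 | methyl 2-[(3S,6R)-6-methoxy-6-[(6E)-15-oxohexadec-6-en-4-yn-1-yl]-1,2-dioxan-3-yl]acetate | CO[C@@]1(CCCC#C/C=C/CCCCCCCC(C)=O)CC[C@@H](CC(=O)OC)OO1 | intermediate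
27 | 2-[(3S,6R)-6-methoxy-6-[(6E)-15-oxohexadec-6-en-4-yn-1-yl]-1,2-dioxan-3-yl]acetic acid | CO[C@@]1(CCCC#C/C=C/CCCCCCCC(C)=O)CC[C@@H](CC(=O)O)OO1 | target

**Step count and risks**

Total: 18 steps. Longest linear sequence: 15 steps (1, 2, 4–14, 17, 18) from methoxyallene; steps 3, 15 and 16 prepare the two side fragments.

Step 9 (ring-closing metathesis). What may go wrong: the carbene loads only slowly onto either of the two branched, allylically oxygenated vinyl groups, so that electron transfer from ruthenium to the O–O bond and alkene isomerisation overtake ring closure. Fallback, a relay metathesis that sets out from lactol 10 and returns at 16: Wittig reaction of 10 with the ylide from hex-5-en-1-yltriphenylphosphonium bromide should give the relay dienol F1. Oxidation under the conditions of step 7 should pass through the aldehyde F2 to the acid F3, and methylation as in step 8 should give the methyl ester F4. With the same ruthenium catalyst the carbene should load on the unhindered terminal alkene of the tether, expel cyclopentene and so be delivered directly to C4, from where it closes onto the C6 vinyl group to give 16.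

Step 4 (peroxide O-alkylation). What may go wrong: the hindered tertiary peroxide anion acts as a base rather than a nucleophile, so that elimination of triflate to the butenolide and reversible attack at the lactone carbonyl consume 7 before substitution occurs. Fallback, with the roles of the two fragments exchanged, setting out from triflate 7 and allenyl ether 4 and returning at 9 (step 2 is then not needed): displacement of the triflate of 7 by unhindered anhydrous H2O2 in ether with 2,6-lutidine at −40 → 0 °C should give, with the same SN2 inversion, the hydroperoxy lactone F5. PPTS-catalysed addition of its O–H across the enol ether double bond of 4 in CH2Cl2 at 0 °C (perketalisation of a hydroperoxide) should then form the mixed methyl peroxyketal 9.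

Step 6 (methylenation of the lactol). What may go wrong: the basic ylide enolises the α-peroxy aldehyde tautomer, which then fragments at the O–O bond (Kornblum–DeLaMare pathway) or epimerises at the peroxy carbon before olefination takes place. Fallback, a two-stage Peterson olefination that sets out from 10 and returns at 12: the weakly basic, strongly carbonyl-seeking reagent from Me3SiCH2MgCl and CeCl3 in THF at −78 °C should add to the lactol to give the β-hydroxysilane diol F6, and KOtBu in THF at 0 °C should then effect syn elimination of silanolate to the vinyl compound 12, with no enolisable carbonyl present during the basic stage.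

**Further compounds**

F1 | step 9 | (3R,4Z)-3-({7-[(tert-butyldimethylsilyl)oxy]-3-methoxyhept-1-en-3-yl}peroxy)deca-4,9-dien-1-ol | COC(C=C)(CCCCO[Si](C)(C)C(C)(C)C)OO[C@@H](/C=C\CCCC=C)CCO
F2 | step 9 | (3R,4Z)-3-({7-[(tert-butyldimethylsilyl)oxy]-3-methoxyhept-1-en-3-yl}peroxy)deca-4,9-dienal | COC(C=C)(CCCCO[Si](C)(C)C(C)(C)C)OO[C@@H](/C=C\CCCC=C)CC=O
F3 | step 9 | (3R,4Z)-3-({7-[(tert-butyldimethylsilyl)oxy]-3-methoxyhept-1-en-3-yl}peroxy)deca-4,9-dienoic acid | COC(C=C)(CCCCO[Si](C)(C)C(C)(C)C)OO[C@@H](/C=C\CCCC=C)CC(=O)O
F4 | step 9 | methyl (3R,4Z)-3-({7-[(tert-butyldimethylsilyl)oxy]-3-methoxyhept-1-en-3-yl}peroxy)deca-4,9-dienoate | COC(C=C)(CCCCO[Si](C)(C)C(C)(C)C)OO[C@@H](/C=C\CCCC=C)CC(=O)OC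
F5 | step 4 | (3R)-3-hydroperoxyoxolan-2-one | OO[C@@H]1CCOC1=O
F6 | step 6 | (3R)-3-({7-[(tert-butyldimethylsilyl)oxy]-3-methoxyhept-1-en-3-yl}peroxy)-5-(trimethylsilyl)pentane-1,4-diol | COC(C=C)(CCCCO[Si](C)(C)C(C)(C)C)OO[C@@H](C(O)C[Si](C)(C)C)CCO
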